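## Analysis of the target

The target 13 is a tetrahydrofuran whose ring atoms are numbered here O1, C2, C3, C4 and C5. C2 bears the 3,4-dihydroxyphenyl ring, C3 the hydroxymethyl carbon C6, C4 is a fully substituted carbinol carrying the free hydroxyl and the benzylic carbon C7 of the 3,4-dimethoxybenzyl group, and C5 is a plain CH2. The three contiguous stereocentres are 2R, 3R and 4R. The aryl group on C2, the C6 arm on C3 and the hydroxyl on C4 lie on one face of the ring and only C7 lies on the other, so C2 and C3 are cis-substituted and C7 is trans to C6. The sensitive sites are the catechol (air oxidation, above all under base) and the C2–O1 bond, a benzylic ether para to an oxygen donor: acid can ionise it and let the crowded cis C2/C3 pair relax to trans, and hydrogenolysis can cleave it. The difficulty is therefore to build a contra-thermodynamic cis pair next to a tetrasubstituted carbinol centre and to keep both through the end-game. The strategy rests on the path O1–C2–C3–C4–C5: with C5 raised to the carboxyl level the ring is a γ-lactone in which C2–C3 joins an aryl aldehyde carbon to the β-carbon of a four-carbon enal (C5, C4, C3, C6), and in which C4 is the enolisable α-carbon that can take up its oxygen and its benzyl group one after the other.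

## Retrosynthetic reasoning

**13 to 12.** The last disconnection is that of four O–benzyl bonds (two phenolic, one on C6–O, one on C4–O). Using one protecting group for all four hydroxyls means that the catechol is released in a single neutral operation at the very end, with no acid near C2–O1 and no base near the catechol.

**12 to 10 through 11.** No skeletal bond is cut here; C5 is re-oxidised in the retrosynthetic sense from CH2 in 12 through the lactol 11 to the lactone carbonyl of 10. This makes C4 the α-carbon of a carbonyl group. The forward reaction has to remove the carbonyl oxygen without touching C2–O1, which is why it is done in two stages: hydride to the lactol, then ionisation of the hemiacetal carbon only, at low temperature, with a silane as hydride donor.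

**10 to 8 and 9.** The C4–C7 bond is cut, giving the α-benzyloxy lactone 8 and the benzylic bromide 9. C4–C7 is cut before C4–O because the group that enters a planar lactone enolate second ends up anti to the C6 arm (and to the aryl group, which is on the same face). In the target C7 is anti and the hydroxyl is syn, so oxygen has to go in first and carbon second. The forward reaction must create the quaternary centre with this facial preference.

**8 to 7 to 6.** The C4–O bond is cut back to the unsubstituted lactone 6; in the forward sense the enolate of 6 is oxidised to 7 and the new hydroxyl is benzylated. The configuration of C4 in 7 and 8 is of no consequence, because C4 becomes planar again in the next enolisation.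

**6 to 4 and 5.** Both C2–C3 and O1–C5 are cut, which leads to the enal 4 and the aryl aldehyde 5. This is the disconnection that simplifies most: it removes the ring, two skeletal bonds and two stereocentres at once, and both fragments are trivial. The forward reaction, a carbene-catalysed homoenolate annulation, must join the β-carbon of 4 to the carbonyl carbon of 5, give the cis lactone, fix the absolute configuration through the chiral catalyst, and avoid self-condensation of 4. The C6 oxygen is carried as a benzyl ether: an alkoxide is a poorer leaving group than a silanolate or a carboxylate, so the homoenolate is not drained by γ-elimination. The benzyl ether also survives the later Lewis acid and leaves together with the other three.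

**4 to 2 to 1.** The enal 4 comes from the symmetrical diol 1 by monobenzylation to 2 and oxidation. The oxidation first gives the Z-enal 3, which equilibrates to the E-isomer 4 required for the homoenolate geometry.

## Alternatives that were turned down

**Alternative 1:** The disconnection removes the catechol ring itself. Two of its carbons come from an ethynyl group on C2 of an otherwise finished ring, the alkynyl tetrahydrofuran A2, and four from 2,3-bis(trimethylsilyloxy)buta-1,3-diene A3. In the forward key step a reduced cobalt catalyst generated from CoBr2(dppe), Zn and ZnI2 joins alkyne and diene by [4+2] cycloaddition to the cyclohexa-1,4-diene A4, which DDQ dehydrogenates to the bis(trimethylsilyl) catechol ether A1.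

- For it: while C2 carries an alkyne and not an electron-rich arene, C2–O1 is not a donor-stabilised benzylic ether, so acids and Lewis acids are harmless in the earlier steps. The diene is symmetrical, so there is no regiochemical question. The catechol appears as silyl ethers that fall off with fluoride, so no hydrogenolysis is needed next to a benzylic ether. On this last point the alternative is stronger than the chosen route.
- Against it: the cycloaddition forms no stereocentre and no bond of the heterocycle. All three stereocentres of A2 would have to come from a separate sequence about as long as the whole chosen route, with a propargylic carbon in place of the benzylic one. A3 and A4 are silyl enol ethers that ZnI2 and traces of water degrade, and the free tertiary hydroxyl of A2 is a proton source in the same flask. DDQ is unselective here: it also dehydrogenates silyl enol ethers to enones and can abstract hydride from C7 and, once the arene exists, from C2.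
- Comparison: in exchange for the gentler end-game, the chosen strategy uses a purchased arene and a key step that closes the ring and sets two stereocentres together.

**Alternative 2:** The disconnection cuts C2–C3 together with a temporary bond from the aldehyde oxygen to the carbon that becomes C6. The forward key step is a Paternò–Büchi [2+2] photocycloaddition of 3,4-bis(pivaloyloxy)benzaldehyde A6 with 3-(3,4-dimethoxybenzyl)furan A7. The excited aldehyde attacks the unsubstituted furan double bond through a 1,4-diradical and closes the cis-fused oxetane A5 with the aryl group exo.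

- For it: no reagent is consumed and both partners are simple. The bicyclic adduct locks the aryl group and the future C6 cis. Its remaining enol ether already carries C7 and offers a convex face for oxygenation at C4, so the relative configuration of all three centres is encoded more rigidly than in the chosen route. On diastereocontrol the alternative is the stronger one.
- Against it: there is no handle for absolute configuration, because a photochemical step without a chiral controller gives the racemate and a resolution would discard half of the material. Site selectivity between the two furan double bonds is uncertain, since the benzyl-substituted one is the more electron-rich. The adduct is also the wrong heterocycle: the oxygen on C2 is tied to C6 and not to C5. The acetal would have to be opened, C6 reduced, C5 brought to the level of a CH2 and the ring closed again, all on an acid-labile aryl oxetane acetal, and the pivalates need hydride or base for removal.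
- Comparison: the chosen route closes the correct ring directly, under a chiral catalyst, at the lactone oxidation level that is then used to build C4.

**Alternative 3:** The disconnection cuts C4–C5 and C7–aryl at the carbinol carbon and leads to three components: the alkenyl boronic ester A9, in which C4=C7 is a 1,1-disubstituted alkene and C2 and C3 are already in place; (isopropoxydimethylsilyl)methylmagnesium chloride A10, which brings C5; and 3,4-dimethoxyphenyl trifluoromethanesulfonate A11. In the forward key step A10 adds to boron to give the ate complex. Zerovalent palladium from Pd(OAc)2/MandyPhos inserts into the C–O bond of A11, the cationic aryl complex of divalent palladium binds the alkene, the silylmethyl group migrates from boron to C4 as palladium bonds to C7, and reductive elimination forms C7–aryl. The product is the tertiary boronic ester A8; oxidation of C–B and C–Si and an etherification would follow.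

- For it: C4 is set by a chiral ligand and not by the bias of a ring, which in principle is the stronger form of control. The dimethoxyphenyl unit enters as a stable aryl triflate and not as a labile benzylic bromide.
- Against it: A9 contains C2 and C3 and would itself need an asymmetric aldol-type sequence plus the installation of the alkenyl boronate. The migration terminus is a 1,1-disubstituted alkene next to a branched stereogenic carbon, the most demanding substrate class for this coupling, and the ligand would have to cooperate with the resident centres. Halide from the Grignard reagent slows the palladium cycle. After the coupling two oxidations and a ring closure by displacement at the neopentyl C5 remain.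
- Comparison: the chosen route sets C4 by two inexpensive enolate operations whose facial bias is reinforced by both cis substituents, and it is several steps shorter.

Key step: step 3

Assumption: the sense of induction of the aminoindanol-derived carbene for this enal/aldehyde pair cannot be read from the structures with certainty; the catalyst antipode that delivers (4R,5R)-6 is used, and both antipodes are accessible.

## Route

Step 1
Reactants: 1 (Z)-but-2-ene-1,4-diol
Product: 2 (Z)-4-(benzyloxy)but-2-en-1-ol
Conditions: NaH (1.0 equiv), THF, 0 °C; BnBr (1.0 equiv), Bu4NI (cat.), 0 °C to rt; 1 used in threefold excess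
Reagents that add atoms: benzyl bromide, BrCc1ccccc1
Why: Williamson etherification of a cheap symmetrical diol; the excess of 1 should suppress dibenzylation, and unreacted 1 is removed by aqueous extraction.

Step 2
Reactants: 2 (Z)-4-(benzyloxy)but-2-en-1-ol
Product: 4 (E)-4-(benzyloxy)but-2-enal, via (Z)-4-(benzyloxy)but-2-enal 3 (not isolated)
Conditions: pyridinium chlorochromate [C5H5NH][CrO3Cl] (1.5 equiv), Celite, CH2Cl2, rt
Reagents that add atoms: none
Why: Chlorochromate oxidation of the primary allylic alcohol gives the Z-enal 3, and the mildly acidic pyridinium medium should equilibrate it to the conjugated, less strained E-isomer 4 under thermodynamic control; any residual Z-isomer is expected to isomerise on brief exposure to a trace of acid.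

Step 3
Reactants: 4 (E)-4-(benzyloxy)but-2-enal; 5 3,4-bis(benzyloxy)benzaldehyde
Product: 6 (4R,5R)-4-[(benzyloxy)methyl]-5-[3,4-bis(benzyloxy)phenyl]dihydrofuran-2(3H)-one (4,5-cis)
Conditions: the appropriate enantiomer of cis-2-mesityl-5a,10b-dihydro-4H,6H-indeno[2,1-b][1,2,4]triazolo[4,3-d][1,4]oxazin-2-ium chloride (10 mol%), DBU (10 mol%), THF, rt; 5 (2 equiv), 4 added over several hours by syringe pump
Reagents that add atoms: none
Why: DBU deprotonates the triazolium salt and the free carbene adds to the formyl carbon of 4; proton transfer gives the conjugated hydroxy-enamine, a homoenolate equivalent whose nucleophilic site is the former β-carbon (C3). This carbon adds to the carbonyl carbon of 5 and forms C2–C3, leaving an enol azolium that tautomerises to the acyl azolium with C5 as the acyl carbon. The C2 alkoxide then attacks that acyl carbon in a 5-exo-trig acyl substitution that forms O1–C5, closes the γ-lactone and releases the carbene. The closest known reaction type is the carbene-catalysed homoenolate annulation of enals with aromatic aldehydes, which gives cis-4,5-disubstituted γ-butyrolactones. C2 and C3 are created together in the C–C bond-forming addition: their cis relationship should follow from the compact arrangement in which the aldehyde oxygen stays close to the hydroxy-enamine OH, and the absolute configuration is controlled by the chiral carbene, whose fused indane and N-mesityl group leave one face of the homoenolate open. The step needs cross-selectivity (the homoenolate of 4 must add to 5 and not to a second molecule of 4), cis selectivity and enantiofacial selectivity. Keeping 4 at low concentration against an excess of 5, which cannot itself form a homoenolate, serves the first; the C6 benzyl ether is not a leaving group, so the homoenolate is not lost by elimination, and neither new centre is acidic, so the kinetic cis preference is not eroded by the base.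

Step 4
Reactants: 6 (4R,5R)-4-[(benzyloxy)methyl]-5-[3,4-bis(benzyloxy)phenyl]dihydrofuran-2(3H)-one
Product: 7 (3S,4S,5R)-4-[(benzyloxy)methyl]-5-[3,4-bis(benzyloxy)phenyl]-3-hydroxydihydrofuran-2(3H)-one (3,4-trans)
Conditions: KN(SiMe3)2 (1.15 equiv), THF, −78 °C; 2-(phenylsulfonyl)-3-phenyloxaziridine (1.3 equiv), −78 °C; AcOH quench
Reagents that add atoms: 2-(phenylsulfonyl)-3-phenyloxaziridine, O=S(=O)(c1ccccc1)N1OC1c1ccccc1
Why: Electrophilic hydroxylation of the lactone enolate by the N-sulfonyloxaziridine (Davis oxidation); oxygen should arrive anti to the C6 arm, but this centre is made planar again in step 6, so its configuration is not critical. The potassium counter-ion limits addition of the enolate to the sulfonimine by-product.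

Step 5
Reactants: 7 (3S,4S,5R)-4-[(benzyloxy)methyl]-5-[3,4-bis(benzyloxy)phenyl]-3-hydroxydihydrofuran-2(3H)-one
Product: 8 (3S,4R,5R)-3-(benzyloxy)-4-[(benzyloxy)methyl]-5-[3,4-bis(benzyloxy)phenyl]dihydrofuran-2(3H)-one
Conditions: BnBr (3 equiv), Ag2O (2 equiv), 4 Å molecular sieves, CH2Cl2, rt, dark
Reagents that add atoms: benzyl bromide, BrCc1ccccc1
Why: Ag2O-promoted Williamson benzylation of an α-hydroxy lactone under non-basic conditions, so that no free alkoxide opens the lactone; the benzyl ether is chosen because it tolerates the enolate, hydride and Lewis acid steps and leaves in the final hydrogenolysis.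

Step 6
Reactants: 8 (3S,4R,5R)-3-(benzyloxy)-4-[(benzyloxy)methyl]-5-[3,4-bis(benzyloxy)phenyl]dihydrofuran-2(3H)-one; 9 4-(bromomethyl)-1,2-dimethoxybenzene
Product: 10 (3R,4R,5R)-3-(benzyloxy)-4-[(benzyloxy)methyl]-5-[3,4-bis(benzyloxy)phenyl]-3-(3,4-dimethoxybenzyl)dihydrofuran-2(3H)-one
Conditions: LiN(SiMe3)2 (1.2 equiv), THF, −78 °C; 9 (1.5 equiv, freshly purified), DMPU, −78 to −40 °C
Reagents that add atoms: none
Why: SN2 alkylation of the α-alkoxy lactone enolate with a reactive benzylic bromide; the planar enolate should be attacked on the face opposite the C6 arm and the C2 aryl group, which are both on the same face, so C7 ends trans to C6 and the benzyloxy group cis to it. This substrate-controlled step sets the C4 stereocentre of the target, which is why oxygen was introduced before carbon.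

Step 7
Reactants: 10 (3R,4R,5R)-3-(benzyloxy)-4-[(benzyloxy)methyl]-5-[3,4-bis(benzyloxy)phenyl]-3-(3,4-dimethoxybenzyl)dihydrofuran-2(3H)-one
Product: 11 (3R,4R,5R)-3-(benzyloxy)-4-[(benzyloxy)methyl]-5-[3,4-bis(benzyloxy)phenyl]-3-(3,4-dimethoxybenzyl)tetrahydrofuran-2-ol (mixture of anomers)
Conditions: i-Bu2AlH (1.3 equiv), CH2Cl2, −78 °C; aqueous potassium sodium tartrate
Reagents that add atoms: none
Why: Partial hydride reduction of a lactone to the lactol; the tetrahedral aluminium hemiacetal is stable at −78 °C, so over-reduction to the diol should not occur, and benzyl ethers are inert.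

Step 8
Reactants: 11 (3R,4R,5R)-3-(benzyloxy)-4-[(benzyloxy)methyl]-5-[3,4-bis(benzyloxy)phenyl]-3-(3,4-dimethoxybenzyl)tetrahydrofuran-2-ol
Product: 12 (2R,3R,4R)-4-(benzyloxy)-3-[(benzyloxy)methyl]-2-[3,4-bis(benzyloxy)phenyl]-4-(3,4-dimethoxybenzyl)tetrahydrofuran
Conditions: Et3SiH (3 equiv), BF3·OEt2 (1.5 equiv), CH2Cl2, −78 to −40 °C; Et3N then aqueous NaHCO3 at low temperature
Reagents that add atoms: none
Why: Ionic hydrogenation of a lactol: the Lewis acid ionises the hemiacetal carbon C5 to the cyclic oxocarbenium ion and the silane delivers hydride to it, as in the reduction of benzylated furanose lactols to anhydro-alditols. No stereocentre is formed, and the low temperature should keep the benzylic C2–O1 bond from ionising.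

Step 9
Reactants: 12 (2R,3R,4R)-4-(benzyloxy)-3-[(benzyloxy)methyl]-2-[3,4-bis(benzyloxy)phenyl]-4-(3,4-dimethoxybenzyl)tetrahydrofuran
Product: 13 4-[(2R,3R,4R)-4-(3,4-dimethoxybenzyl)-4-hydroxy-3-(hydroxymethyl)tetrahydrofuran-2-yl]benzene-1,2-diol
Conditions: H2 (1 atm), Pd(OH)2/C (20 wt%), EtOAc–MeOH, rt; filtration under argon
Reagents that add atoms: none
Why: Catalytic hydrogenolysis of the four O-benzyl groups under neutral conditions; primary benzyl C–O bonds should be cleaved much faster than the secondary, hindered benzylic C2–O1 bond of the ring, and the aryl methyl ethers are inert. No stereocentre is touched.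

## Compound list

1 | (Z)-but-2-ene-1,4-diol | OC/C=C\CO | starting material
2 | (Z)-4-(benzyloxy)but-2-en-1-ol | OC/C=C\COCc1ccccc1 | intermediate
3 | (Z)-4-(benzyloxy)but-2-enal | O=C/C=C\COCc1ccccc1 | intermediate
4 | (E)-4-(benzyloxy)but-2-enal | O=C/C=C/COCc1ccccc1 | intermediate
5 | 3,4-bis(benzyloxy)benzaldehyde | O=Cc1ccc(OCc2ccccc2)c(OCc2ccccc2)c1 | starting material
6 | (4R,5R)-4-[(benzyloxy)methyl]-5-[3,4-bis(benzyloxy)phenyl]dihydrofuran-2(3H)-one | O=C1O[C@@H](c2ccc(OCc3ccccc3)c(OCc3ccccc3)c2)[C@@H](COCc2ccccc2)C1 | intermediate
7 | (3S,4S,5R)-4-[(benzyloxy)methyl]-5-[3,4-bis(benzyloxy)phenyl]-3-hydroxydihydrofuran-2(3H)-one | O=C1O[C@@H](c2ccc(OCc3ccccc3)c(OCc3ccccc3)c2)[C@@H](COCc2ccccc2)[C@@H]1O | intermediate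
8 | (3S,4R,5R)-3-(benzyloxy)-4-[(benzyloxy)methyl]-5-[3,4-bis(benzyloxy)phenyl]dihydrofuran-2(3H)-one | O=C1O[C@@H](c2ccc(OCc3ccccc3)c(OCc3ccccc3)c2)[C@@H](COCc2ccccc2)[C@@H]1OCc2ccccc2 | intermediate
9 | 4-(bromomethyl)-1,2-dimethoxybenzene | COc1ccc(CBr)cc1OC | starting material
10 | (3R,4R,5R)-3-(benzyloxy)-4-[(benzyloxy)methyl]-5-[3,4-bis(benzyloxy)phenyl]-3-(3,4-dimethoxybenzyl)dihydrofuran-2(3H)-one | O=C1O[C@@H](c2ccc(OCc3ccccc3)c(OCc3ccccc3)c2)[C@@H](COCc2ccccc2)[C@]1(OCc2ccccc2)Cc2ccc(OC)c(OC)c2 | intermediate
11 | (3R,4R,5R)-3-(benzyloxy)-4-[(benzyloxy)methyl]-5-[3,4-bis(benzyloxy)phenyl]-3-(3,4-dimethoxybenzyl)tetrahydrofuran-2-ol (anomers) | OC1O[C@@H](c2ccc(OCc3ccccc3)c(OCc3ccccc3)c2)[C@@H](COCc2ccccc2)[C@]1(OCc2ccccc2)Cc2ccc(OC)c(OC)c2 | intermediate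
12 | (2R,3R,4R)-4-(benzyloxy)-3-[(benzyloxy)methyl]-2-[3,4-bis(benzyloxy)phenyl]-4-(3,4-dimethoxybenzyl)tetrahydrofuran | C1O[C@@H](c2ccc(OCc3ccccc3)c(OCc3ccccc3)c2)[C@@H](COCc2ccccc2)[C@]1(OCc2ccccc2)Cc2ccc(OC)c(OC)c2 | intermediate
13 | 4-[(2R,3R,4R)-4-(3,4-dimethoxybenzyl)-4-hydroxy-3-(hydroxymethyl)tetrahydrofuran-2-yl]benzene-1,2-diol | COc1ccc(C[C@]2(O)CO[C@@H](c3ccc(O)c(O)c3)[C@H]2CO)cc1OC | target

## Step count and least certain steps

Total step count: 9. Longest linear sequence: 9 steps (1 to 13); 5 and 9 enter as purchased materials.

**Step 3 (key step).** The most likely failure is loss of cross-selectivity: the homoenolate adds to a second molecule of the enal, which is the more electrophilic aldehyde, faster than to the electron-rich aldehyde 5. Where the cross-product does form, facial discrimination by the carbene may be incomplete. The first adjustments are a Lewis-acid co-catalyst such as LiCl and enrichment by crystallisation of 6 or 7.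

The fallback replaces catalysis by an auxiliary-controlled anti-aldol reaction; it sets out from 5 and comes back at 6. (R)-4-Benzyloxazolidin-2-one is N-acylated with pent-4-enoyl chloride (n-BuLi, THF, −78 °C) to (R)-4-benzyl-3-(pent-4-enoyl)oxazolidin-2-one F1. F1 and 5 are combined under the magnesium-catalysed anti-aldol conditions (MgCl2 cat., Et3N, Me3SiCl, EtOAc, rt) and should give the O-trimethylsilyl anti-aldol adduct F2. The chelated magnesium enolate is expected to be attacked on the face away from the benzyl group of the auxiliary, which for the (R)-auxiliary corresponds to the (2S) α-centre and, with the anti relationship, to the (R)-carbinol. Acidic methanol frees the anti-aldol adduct F3, and LiBH4 (THF, one equivalent of water, 0 °C) removes the auxiliary reductively to give the 1,3-diol F4. The primary hydroxyl is benzylated through the stannylene acetal (Bu2SnO, toluene, reflux; BnBr, CsF, DMF) to the primary benzyl ether F5. Cleavage of the terminal alkene (OsO4 cat., NaIO4, 2,6-lutidine, dioxane–water) gives an aldehyde that closes onto the C2 hydroxyl as the lactol F6, and oxidation (TEMPO cat., PhI(OAc)2, CH2Cl2) gives 6. The anti-aldol relationship maps onto the cis lactone because C6 is the former imide carbon and C4–C5 the former allyl group.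

**Step 6.** The most likely failure is slow alkylation of the hindered, tetrasubstituted α-alkoxy enolate. On warming, the enolate would then decompose (ring opening to a ketene, or migration of the O-benzyl group to carbon) before the C4–C7 bond forms, while 9 degrades.

The fallback replaces the SN2 step by carbonyl addition and deoxygenation; it sets out from 8 and comes back at 10. The lithium enolate of 8 is treated at −78 °C with 3,4-dimethoxybenzaldehyde; aldol addition is fast at that temperature, again anti to C6, and gives the β-hydroxy lactone F7 as C7 epimers. Thioacylation under neutral conditions (PhOC(S)Cl, DMAP, MeCN, rt; no alkoxide, to avoid retro-aldol cleavage) gives the O-phenyl thionocarbonate F8. Bu3SnH/AIBN (toluene, 90 °C) removes the C7 oxygen by Barton–McCombie deoxygenation through a benzylic radical and gives 10.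

**Step 8.** The most likely failure is ionisation of the benzylic C2–O1 bond in competition with ionisation at C5, because the oxocarbenium ion at C5 is destabilised by the adjacent C4–O bond. That would lead to epimerisation at C2 or to reductive opening of the ring.

The fallback avoids any Lewis acid; it sets out from 10 and comes back at 12, bypassing 11. LiAlH4 (THF, 0 °C) reduces the lactone to the 1,4-diol F9. The primary C5 hydroxyl is sulfonylated selectively (TsCl, Et3N, DMAP cat., CH2Cl2, 0 °C) to the primary monotosylate F10. KOt-Bu (THF, rt to 50 °C) closes the ring by 5-exo-tet displacement of the tosylate by the C2 alkoxide; the C2–O bond is never broken, so C2 cannot epimerise.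

**Step 9.** The most likely failure is over-reduction: hydrogenolysis of the ring bond C2–O1 while the hindered tertiary benzyl ether on C4 is still being cleaved.

The fallback changes the protecting group on the C4 oxygen, so that only unhindered benzyl ethers remain for the last step; it also bypasses step 5. It sets out from 7 and comes back at 13. 7 is silylated (Et3SiCl, imidazole, DMF) to the triethylsilyl ether F11. Alkylation with 9 as in step 6 gives the quaternary silyloxy lactone F12, and i-Bu2AlH as in step 7 gives the silyloxy lactol F13. Et3SiH/BF3·OEt2 as in step 8 gives the silyloxy tetrahydrofuran F14, and Bu4NF (THF) converts it to the tertiary alcohol F15. A short hydrogenolysis over Pd(OH)2/C then removes the two phenolic and the one primary benzyl ether and gives 13.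

## Further compounds

F1 | step 3 | (R)-4-benzyl-3-(pent-4-enoyl)oxazolidin-2-one | C=CCCC(=O)N1C(=O)OC[C@H]1Cc1ccccc1
F2 | step 3 | (R)-4-benzyl-3-[(2S)-2-{(R)-[3,4-bis(benzyloxy)phenyl][(trimethylsilyl)oxy]methyl}pent-4-enoyl]oxazolidin-2-one | C[Si](C)(C)O[C@@H](c1ccc(OCc2ccccc2)c(OCc2ccccc2)c1)[C@H](CC=C)C(=O)N1C(=O)OC[C@H]1Cc1ccccc1
F3 | step 3 | (R)-4-benzyl-3-[(2S)-2-{(R)-[3,4-bis(benzyloxy)phenyl](hydroxy)methyl}pent-4-enoyl]oxazolidin-2-one | O[C@@H](c1ccc(OCc2ccccc2)c(OCc2ccccc2)c1)[C@H](CC=C)C(=O)N1C(=O)OC[C@H]1Cc1ccccc1
F4 | step 3 | (1R,2R)-2-allyl-1-[3,4-bis(benzyloxy)phenyl]propane-1,3-diol | O[C@@H](c1ccc(OCc2ccccc2)c(OCc2ccccc2)c1)[C@H](CC=C)CO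
F5 | step 3 | (1R,2R)-2-[(benzyloxy)methyl]-1-[3,4-bis(benzyloxy)phenyl]pent-4-en-1-ol | O[C@@H](c1ccc(OCc2ccccc2)c(OCc2ccccc2)c1)[C@H](CC=C)COCc1ccccc1
F6 | step 3 | (4R,5R)-4-[(benzyloxy)methyl]-5-[3,4-bis(benzyloxy)phenyl]tetrahydrofuran-2-ol (anomers) | OC1O[C@@H](c2ccc(OCc3ccccc3)c(OCc3ccccc3)c2)[C@@H](COCc2ccccc2)C1
F7 | step 6 | (3S,4R,5R)-3-(benzyloxy)-4-[(benzyloxy)methyl]-5-[3,4-bis(benzyloxy)phenyl]-3-[(3,4-dimethoxyphenyl)(hydroxy)methyl]dihydrofuran-2(3H)-one (carbinol epimers) | O=C1O[C@@H](c2ccc(OCc3ccccc3)c(OCc3ccccc3)c2)[C@@H](COCc2ccccc2)[C@]1(OCc2ccccc2)C(O)c2ccc(OC)c(OC)c2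
F8 | step 6 | O-{[(3S,4R,5R)-3-(benzyloxy)-4-[(benzyloxy)methyl]-5-[3,4-bis(benzyloxy)phenyl]-2-oxotetrahydrofuran-3-yl](3,4-dimethoxyphenyl)methyl} O-phenyl carbonothioate | O=C1O[C@@H](c2ccc(OCc3ccccc3)c(OCc3ccccc3)c2)[C@@H](COCc2ccccc2)[C@]1(OCc2ccccc2)C(OC(=S)Oc2ccccc2)c2ccc(OC)c(OC)c2
F9 | step 8 | (1R,2R,3R)-3-(benzyloxy)-2-[(benzyloxy)methyl]-1-[3,4-bis(benzyloxy)phenyl]-3-(3,4-dimethoxybenzyl)butane-1,4-diol | O[C@@H](c1ccc(OCc2ccccc2)c(OCc2ccccc2)c1)[C@@H](COCc1ccccc1)[C@](CO)(OCc1ccccc1)Cc1ccc(OC)c(OC)c1
F10 | step 8 | (2R,3R,4R)-2-(benzyloxy)-3-[(benzyloxy)methyl]-4-[3,4-bis(benzyloxy)phenyl]-2-(3,4-dimethoxybenzyl)-4-hydroxybutyl 4-methylbenzenesulfonate | O[C@@H](c1ccc(OCc2ccccc2)c(OCc2ccccc2)c1)[C@@H](COCc1ccccc1)[C@](COS(=O)(=O)c1ccc(C)cc1)(OCc1ccccc1)Cc1ccc(OC)c(OC)c1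
F11 | step 9 | (3S,4R,5R)-4-[(benzyloxy)methyl]-5-[3,4-bis(benzyloxy)phenyl]-3-[(triethylsilyl)oxy]dihydrofuran-2(3H)-one | O=C1O[C@@H](c2ccc(OCc3ccccc3)c(OCc3ccccc3)c2)[C@@H](COCc2ccccc2)[C@@H]1O[Si](CC)(CC)CC
F12 | step 9 | (3R,4R,5R)-4-[(benzyloxy)methyl]-5-[3,4-bis(benzyloxy)phenyl]-3-(3,4-dimethoxybenzyl)-3-[(triethylsilyl)oxy]dihydrofuran-2(3H)-one | O=C1O[C@@H](c2ccc(OCc3ccccc3)c(OCc3ccccc3)c2)[C@@H](COCc2ccccc2)[C@]1(O[Si](CC)(CC)CC)Cc2ccc(OC)c(OC)c2
F13 | step 9 | (3R,4R,5R)-4-[(benzyloxy)methyl]-5-[3,4-bis(benzyloxy)phenyl]-3-(3,4-dimethoxybenzyl)-3-[(triethylsilyl)oxy]tetrahydrofuran-2-ol (anomers) | OC1O[C@@H](c2ccc(OCc3ccccc3)c(OCc3ccccc3)c2)[C@@H](COCc2ccccc2)[C@]1(O[Si](CC)(CC)CC)Cc2ccc(OC)c(OC)c2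
F14 | step 9 | (2R,3R,4R)-3-[(benzyloxy)methyl]-2-[3,4-bis(benzyloxy)phenyl]-4-(3,4-dimethoxybenzyl)-4-[(triethylsilyl)oxy]tetrahydrofuran | C1O[C@@H](c2ccc(OCc3ccccc3)c(OCc3ccccc3)c2)[C@@H](COCc2ccccc2)[C@]1(O[Si](CC)(CC)CC)Cc2ccc(OC)c(OC)c2
F15 | step 9 | (3R,4R,5R)-4-[(benzyloxy)methyl]-5-[3,4-bis(benzyloxy)phenyl]-3-(3,4-dimethoxybenzyl)tetrahydrofuran-3-ol | C1O[C@@H](c2ccc(OCc3ccccc3)c(OCc3ccccc3)c2)[C@@H](COCc2ccccc2)[C@]1(O)Cc2ccc(OC)c(OC)c2
A1 | alternative 1 | 5-[3,4-bis(trimethylsilyloxy)phenyl]-4-[(tert-butyldimethylsilyloxy)methyl]-3-(3,4-dimethoxybenzyl)tetrahydrofuran-3-ol, configured as in 13 | COc1ccc(C[C@]2(O)CO[C@@H](c3ccc(O[Si](C)(C)C)c(O[Si](C)(C)C)c3)[C@H]2CO[Si](C)(C)C(C)(C)C)cc1OC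
A2 | alternative 1 | 4-[(tert-butyldimethylsilyloxy)methyl]-3-(3,4-dimethoxybenzyl)-5-ethynyltetrahydrofuran-3-ol, configured as in 13 | COc1ccc(C[C@]2(O)CO[C@@H](C#C)[C@H]2CO[Si](C)(C)C(C)(C)C)cc1OC
A3 | alternative 1 | 2,3-bis(trimethylsilyloxy)buta-1,3-diene | C=C(O[Si](C)(C)C)C(=C)O[Si](C)(C)C
A4 | alternative 1 | 5-[4,5-bis(trimethylsilyloxy)cyclohexa-1,4-dien-1-yl]-4-[(tert-butyldimethylsilyloxy)methyl]-3-(3,4-dimethoxybenzyl)tetrahydrofuran-3-ol, configured as in 13 | COc1ccc(C[C@]2(O)CO[C@@H](C3=CCC(O[Si](C)(C)C)=C(O[Si](C)(C)C)C3)[C@H]2CO[Si](C)(C)C(C)(C)C)cc1OC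
A5 | alternative 2 | exo-6-[3,4-bis(pivaloyloxy)phenyl]-4-(3,4-dimethoxybenzyl)-2,7-dioxabicyclo[3.2.0]hept-3-ene | O1[C@@H](c2ccc(OC(=O)C(C)(C)C)c(OC(=O)C(C)(C)C)c2)[C@H]2[C@@H]1OC=C2Cc1ccc(OC)c(OC)c1
A6 | alternative 2 | 3,4-bis(pivaloyloxy)benzaldehyde | O=Cc1ccc(OC(=O)C(C)(C)C)c(OC(=O)C(C)(C)C)c1
A7 | alternative 2 | 3-(3,4-dimethoxybenzyl)furan | COc1ccc(Cc2ccoc2)cc1OC
A8 | alternative 3 | tertiary pinacol boronic ester with the C5 (isopropoxydimethylsilyl)methyl arm and the C7 3,4-dimethoxyphenyl arm | COc1ccc(C[C@](B2OC(C)(C)C(C)(C)O2)(C[Si](C)(C)OC(C)C)[C@H](COCc2ccccc2)[C@@H](O[Si](C)(C)C(C)(C)C)c2ccc(OCc3ccccc3)c(OCc3ccccc3)c2)cc1OC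
A9 | alternative 3 | 1,1-disubstituted alkenyl pinacol boronic ester carrying the C3 benzyloxymethyl and C2 silyloxy(aryl)methyl centres | C=C(B1OC(C)(C)C(C)(C)O1)[C@H](COCc1ccccc1)[C@@H](O[Si](C)(C)C(C)(C)C)c1ccc(OCc2ccccc2)c(OCc2ccccc2)c1
A10 | alternative 3 | (isopropoxydimethylsilyl)methylmagnesium chloride | CC(C)O[Si](C)(C)C[Mg]Cl
A11 | alternative 3 | 3,4-dimethoxyphenyl trifluoromethanesulfonate | COc1ccc(OS(=O)(=O)C(F)(F)F)cc1OC
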